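Everything hinges on disconnecting C13–C14 in ring D. The feature used is that C13, the atom shared by rings C and D, carries the ring C oxygen. With hydrogen in place of C14 it is an oxygen-activated methine, and a diazoacetate on the C16 oxygen puts its carbene carbon within five-ring reach of that C–H. A single dirhodium carbenoid insertion then makes C13–C14, closes ring D as a γ-lactone (C15 carbonyl) and converts a simple secondary ether stereocentre into the quaternary spiro centre without loss of configuration. The precursor is the cis-fused 8-keto decalin bearing the 9,13-spiro tetrahydrofuran (ring C), H at C13 and the C16 diazoacetate.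

Key step: step 15

Assumption: labdane numbering is used and β is the face of the C10 methyl group; the target SMILES encodes a cis-fused decalin (5β-H, 10β-CH3) and is taken as written; compounds 6–10 are racemic and are drawn as the enantiomer that is carried on.

Design notes: on this cis-decalin, reagents reach ring B from the convex β face, so the α-oriented C9 oxygen is not brought in by enolate hydroxylation; instead carbon C11 is delivered to a C9 ketone. Absolute configuration rests on a resolution that costs no extra step (step 7) and on a chiral-pool C4 unit, not on an untested asymmetric cyclisation.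

Step 1
Reactants: 1 nerol
Product: 2 neryl bromide
Conditions: PBr3, Et2O, −10 °C
Reagents that add atoms: phosphorus tribromide BrP(Br)Br
Why: Alcohol-to-bromide exchange through the bromophosphite (SN2 at the primary allylic carbon) is routine for terpene allylic alcohols, and the low temperature keeps the Z alkene (future C5=C10) that later encodes the cis ring fusion.

Step 2
Reactants: 2 neryl bromide; 3 allyl acetoacetate
Product: 5 allyl (6Z)-7,11-dimethyl-3-oxododeca-6,10-dienoate, via acetoacetate dianion 4 (not isolated)
Conditions: 3, NaH, THF, 0 °C; n-BuLi, 0 °C; then 2, 0 °C to rt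
Reagents that add atoms: none
Why: In this dianion alkylation of a β-keto ester only the more basic terminal carbanion attacks the allylic bromide by SN2, which joins C6 to C7 and leaves both alkenes untouched.

Step 3
Reactants: 5 allyl (6Z)-7,11-dimethyl-3-oxododeca-6,10-dienoate
Product: 6 (±)-cis-decalin β-keto ester (allyl 5,5,8a-trimethyl-2-oxodecahydronaphthalene-1-carboxylate; H5 and the C10 methyl both β)
Conditions: SnCl4, CH2Cl2, 0 °C to rt
Reagents that add atoms: none
Why: In this proton-initiated cationic polyene cyclisation terminated by the SnCl4-chelated enol, antiperiplanar addition of C4 and C9 across the Z C5=C10 alkene in a chair-like fold places H5 and the C10 methyl group on the same face, so the cis-decalin should form as a racemate.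

Step 4
Reactants: 6 (±)-cis-decalin β-keto ester
Product: 7 (±)-9-hydroxy β-keto ester
Conditions: dimethyldioxirane, acetone/CH2Cl2, 0 °C
Reagents that add atoms: dimethyldioxirane CC1(C)OO1
Why: Epoxidation of the strongly enolised β-keto ester and collapse of the epoxide (α-hydroxylation of a 1,3-dicarbonyl compound) oxidises C9 only, the electron-poor allyl ester alkene reacting far more slowly, and the C9 configuration does not matter because this centre becomes trigonal in step 6.

Step 5
Reactants: 7 (±)-9-hydroxy β-keto ester
Product: 8 (±)-acyloin (9-hydroxy-8-ketone of the cis-decalin)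
Conditions: Pd(OAc)2 (cat.), PPh3, HCO2H, Et3N, THF, rt
Reagents that add atoms: none
Why: Tsuji–Trost-type deallylation with formate as the hydride source frees the β-keto acid, which loses CO2 at room temperature through the enediol to the acyloin, so the ester that steered the cyclisation leaves under nearly neutral conditions.

Step 6
Reactants: 8 (±)-acyloin
Product: 10 (±)-diosphenol (8-hydroxy-7-en-9-one of the cis-decalin), via 8,9-diketone 9 (not isolated)
Conditions: Dess–Martin periodinane, CH2Cl2, rt
Reagents that add atoms: none
Why: Dess–Martin oxidation of the acyloin (either ketol tautomer serves) gives the 1,2-diketone, which can enolise only towards C7 because C10 is quaternary, so a single diosphenol with the free ketone at C9 should result.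

Step 7
Reactants: 10 (±)-diosphenol; 11 (−)-chloromethyl menthyl ether
Product: 12 8-(menthyloxymethoxy)-7-en-9-one, the diastereomer with 5β-H and 10β-CH3
Conditions: 11, i-Pr2NEt, CH2Cl2, 0 °C to rt; separation of the two diastereomers by crystallisation or chromatography
Reagents that add atoms: none
Why: O-alkylation of the acidic enol by the hard chloromethyl ether masks C8 as a base-stable enol acetal and turns the racemate into two diastereomers that are parted here (classical resolution through a covalent auxiliary), which fixes the absolute configuration of C5 and C10.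

Step 8
Reactants: 13 (S)-2-(2,2-dimethyl-1,3-dioxolan-4-yl)ethanol
Product: 14 (S)-4-(2-iodoethyl)-2,2-dimethyl-1,3-dioxolane
Conditions: I2, PPh3, imidazole, CH2Cl2, 0 °C
Reagents that add atoms: iodine II
Why: Appel-type iodination replaces the primary hydroxyl by SN2 at the future C11 and leaves the chiral-pool stereocentre (future C13) untouched.

Step 9
Reactants: 14 (S)-4-(2-iodoethyl)-2,2-dimethyl-1,3-dioxolane
Product: 16 (S)-1,2-bis(tert-butyldimethylsilyloxy)-4-iodobutane, via iodo diol 15 (not isolated)
Conditions: TsOH (cat.), MeOH, rt; evaporate; t-BuMe2SiOTf, 2,6-lutidine, CH2Cl2, −78 to 0 °C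
Reagents that add atoms: tert-butyldimethylsilyl triflate CC(C)(C)[Si](C)(C)OS(=O)(=O)C(F)(F)F
Why: Transacetalisation followed at once by silylation of the crude diol swaps the acid-labile acetonide for fluoride-labile ethers, so the diol can later be freed without unmasking C8 (a free 8-ketone and 13,16-diol would lock up as a bicyclic ketal under acid), and the iodo diol has no time to close to a tetrahydrofuran.

Step 10
Reactants: 16 (S)-1,2-bis(tert-butyldimethylsilyloxy)-4-iodobutane; 12 8-(menthyloxymethoxy)-7-en-9-one
Product: 18 9α-hydroxy adduct (C11–C16 chain β on C9; 13S), via alkyllithium 17 (not isolated)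
Conditions: 16, t-BuLi (2 equiv), Et2O/pentane, −78 °C; then 12, Et2O, −78 to −40 °C
Reagents that add atoms: none
Why: Lithium–iodine exchange and 1,2-addition of the primary alkyllithium to the 2-alkoxy enone, whose carbonyl has no α-hydrogen, should take place on the convex β face because ring A covers the α face, so C11 ends up β and the C9 oxygen α, and any residue of the enantiomeric decalin would now appear as a separable diastereomer.

Step 11
Reactants: 18 9α-hydroxy adduct
Product: 19 9α,13(S),16-triol with the C8 enol acetal intact
Conditions: Bu4NF, THF, rt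
Reagents that add atoms: none
Why: Fluoride-induced desilylation removes both silyl ethers under non-acidic conditions that the enol acetal tolerates.

Step 12
Reactants: 19 9α,13(S),16-triol
Product: 22 (13R)-9α,13-epoxy spiro ether with free C16–OH and C8 enol acetal, via primary tosylate 20 (not isolated), via terminal epoxide 21 (not isolated)
Conditions: NaH, N-tosylimidazole, THF, 0 to 50 °C
Reagents that add atoms: none
Why: Selective sulfonylation of the primary alkoxide, Williamson closure to the terminal epoxide with retention at C13, and 5-exo-tet opening of that epoxide at C13 by the tertiary C9 alkoxide run in one flask, and the SN2 opening inverts C13 from S to R while it closes ring C and frees C16–OH.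

Step 13
Reactants: 22 (13R)-spiro ether enol acetal
Product: 23 (13R)-spiro ether keto alcohol (8-ketone, C16–OH)
Conditions: 1 M HCl, THF, rt
Reagents that add atoms: none
Why: Enol acetal hydrolysis (protonation at C7, then loss of formaldehyde and menthol) releases the C8 ketone under mild aqueous acid that leaves the saturated ring C ether alone.

Step 14
Reactants: 23 (13R)-spiro ether keto alcohol; 24 bromoacetyl bromide
Product: 26 spiro ether with C13–H and C16 diazoacetate (8-ketone), via bromoacetate 25 (not isolated)
Conditions: 24, NaHCO3, MeCN, 0 °C; extractive work-up; TsNHNHTs, DBU, THF, 0 °C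
Reagents that add atoms: N,N'-ditosylhydrazine Cc1ccc(cc1)S(=O)(=O)NNS(=O)(=O)c1ccc(C)cc1
Why: Acylation of the primary alcohol, then N-alkylation of the ditosylhydrazine by the bromoacetate and base-induced loss of two sulfinate ions, is an established mild route to diazoacetates that leaves the ketone and both ether stereocentres alone.

Step 15
Reactants: 26 spiro ether diazoacetate
Product: 27 bis-spiro 15,16-lactone (8-ketone; 13S)
Conditions: Rh2(OAc)4 (1 mol%), CH2Cl2, reflux, 26 added slowly by syringe pump at high dilution
Reagents that add atoms: none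
Why: Rh2(OAc)4, a carboxylate-bridged dimer of divalent rhodium, takes N2 out of 26, and the electrophilic carbenoid carbon C14 inserts into C13–H through a concerted three-centre transition state with hydride-like transfer of H13 to C14. The closest known reaction type is the dirhodium-catalysed intramolecular C–H insertion of alkyl diazoacetates that gives γ-butyrolactones at tertiary or ether-activated C–H bonds. Ring D closes in the 1,5-insertion mode, the five ring atoms being C14, C15, O, C16 and C13. The quaternary centre C13 is controlled by the configuration already present in 26, because C14 takes the place of H13 with retention (the descriptor changes from R to S only through the priority rules). The step needs site selectivity, and the substrate secures it: C13–H is the only C–H in five-ring reach, it is tertiary and activated by the lone pairs of the ring C oxygen, C9 bears no hydrogen, and C16–H or C12–H would demand a four- or six-membered ring. It also needs the carbenoid to find C13–H before it meets a second diazo molecule, which slow addition at high dilution provides, and H13 lies on the face of ring C next to the flat C8 carbonyl, which is the reason for keeping the ketone free.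

Step 16
Reactants: 27 bis-spiro lactone
Product: 29 8-hydroxy 15-methyl acetal, via lactol 28 (not isolated)
Conditions: i-Bu2AlH, CH2Cl2, −78 °C; aq. KNaC4H4O6 (tartrate); crude in MeOH, PPTS (cat.), rt
Reagents that add atoms: methanol CO
Why: Hydride reduction at low temperature stops at the aluminium hemiacetal of the lactone (and reduces the ketone as well), and Fischer-type acetalisation of the crude lactol masks C15 as a methyl acetal that survives bases, organolithium reagents and oxidants, the new centres at C8 and C15 both being erased later.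

Step 17
Reactants: 29 8-hydroxy 15-methyl acetal
Product: 30 8-keto 15-methyl acetal
Conditions: Dess–Martin periodinane, pyridine, CH2Cl2, rt
Reagents that add atoms: none
Why: Dess–Martin oxidation returns the hindered secondary alcohol to the C8 ketone under buffered conditions that keep the acetal.

Step 18
Reactants: 30 8-keto 15-methyl acetal
Product: 32 6-en-8-one 15-methyl acetal, via trimethylsilyl enol ether 31 (not isolated)
Conditions: LiN(SiMe3)2, Me3SiCl, THF, −78 °C; then Pd(OAc)2, MeCN, rt
Reagents that add atoms: none
Why: In this Saegusa–Ito oxidation the ketone can enolise only towards C7, and palladation of the silyl enol ether followed by β-hydride elimination gives the C6=C7 enone without touching C5.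

Step 19
Reactants: 32 6-en-8-one 15-methyl acetal
Product: 34 8α-acetoxy-8β-methyl-6-ene 15-methyl acetal, via lithium alkoxide 33 (not isolated)
Conditions: MeLi, Et2O/THF, −78 °C; then Ac2O, DMAP, −78 °C to rt
Reagents that add atoms: methyllithium [Li]C; acetic anhydride CC(=O)OC(C)=O
Why: 1,2-Addition of methyllithium to the enone should occur by equatorial attack on the convex β face, because axial attack from the α face meets the syn-axial C1 methylene of ring A, which sets C8 with methyl β and oxygen α, and acylation of the alkoxide in the same flask avoids a separate esterification of a hindered tertiary alcohol.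

Step 20
Reactants: 34 8α-acetoxy-8β-methyl-6-ene 15-methyl acetal
Product: 35 8α-acetoxy-7β-hydroxy-6-ketone 15-methyl acetal
Conditions: RuCl3 (cat.), KHSO5 (as 2 KHSO5·KHSO4·K2SO4), NaHCO3, EtOAc/MeCN/H2O, rt
Reagents that add atoms: potassium peroxymonosulfate [K+].[O-]S(=O)(=O)OO
Why: In this RuO4-catalysed ketohydroxylation the [3+2] addition to the convex β face sets the 7β C–O bond, and the ruthenate ester is oxidised further at the more electron-rich and less hindered C6–H, remote from the acetoxy group, so the ketone should appear at C6 and the hydroxyl at C7 under a bicarbonate buffer that does not enolise C5.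

Step 21
Reactants: 35 8α-acetoxy-7β-hydroxy-6-ketone 15-methyl acetal
Product: 36 15-phenylseleno O,Se-acetal
Conditions: PhSeH, PPTS (cat.), ClCH2CH2Cl, molecular sieves, 40 °C
Reagents that add atoms: benzeneselenol [SeH]c1ccccc1
Why: Acid-catalysed acetal exchange through the C15 oxocarbenium ion is driven by the highly nucleophilic selenol, the weak pyridinium acid leaves the ketol, the tertiary acetate and ring C intact, and the C15 configuration is irrelevant.

Step 22
Reactants: 36 15-phenylseleno O,Se-acetal
Product: 38 target CNP0275274.1, via selenoxide 37 (not isolated)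
Conditions: m-CPBA (1 equiv), CH2Cl2, −78 °C; then Et3N, −78 °C to rt
Reagents that add atoms: none
Why: Selenide oxidation at low temperature and syn elimination of the selenoxide, for which only the C14 hydrogens are available, form the C14=C15 enol ether under amine-buffered, non-acidic conditions that the acid-labile spiro dihydrofuran and the epimerisable C5 should tolerate.

Compound list
1 | nerol, (2Z)-3,7-dimethylocta-2,6-dien-1-ol | CC(C)=CCC/C(C)=C\CO | starting material
2 | neryl bromide, (2Z)-1-bromo-3,7-dimethylocta-2,6-diene | CC(C)=CCC/C(C)=C\CBr | intermediate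
3 | allyl acetoacetate | CC(=O)CC(=O)OCC=C | starting material
4 | sodium lithium dianion of allyl acetoacetate | [Na+].[Li+].[CH2-]C(=O)[CH-]C(=O)OCC=C | intermediate
5 | allyl (6Z)-7,11-dimethyl-3-oxododeca-6,10-dienoate | CC(C)=CCC/C(C)=C\CCC(=O)CC(=O)OCC=C | intermediate
6 | (±)-cis-decalin β-keto ester, 8-ketone, C9 allyl ester, 5β-H, 10β-CH3, C9 epimerisable | O=C1CC[C@@H]2C(C)(C)CCC[C@]2(C)C1C(=O)OCC=C | intermediate
7 | (±)-9-hydroxy β-keto ester, C9 configuration immaterial | O=C1CC[C@@H]2C(C)(C)CCC[C@]2(C)C1(O)C(=O)OCC=C | intermediate
8 | (±)-acyloin, 9-hydroxy-8-ketone, C9 configuration immaterial | O=C1CC[C@@H]2C(C)(C)CCC[C@]2(C)C1O | intermediate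
9 | (±)-8,9-diketone of the cis-decalin | O=C1C(=O)CC[C@@H]2C(C)(C)CCC[C@]12C | intermediate
10 | (±)-diosphenol, 8-hydroxy-7-en-9-one | O=C1C(O)=CC[C@@H]2C(C)(C)CCC[C@]12C | intermediate
11 | (−)-chloromethyl menthyl ether, (1R,2S,5R) | ClCO[C@@H]1C[C@H](C)CC[C@H]1C(C)C | starting material
12 | 8-(menthyloxymethoxy)-7-en-9-one, 5β-H, 10β-CH3, single diastereomer | O=C1C(OCO[C@@H]3C[C@H](C)CC[C@H]3C(C)C)=CC[C@@H]2C(C)(C)CCC[C@]12C | intermediate
13 | (S)-2-(2,2-dimethyl-1,3-dioxolan-4-yl)ethanol | OCC[C@H]1COC(C)(C)O1 | starting material
14 | (S)-4-(2-iodoethyl)-2,2-dimethyl-1,3-dioxolane | ICC[C@H]1COC(C)(C)O1 | intermediate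
15 | (S)-4-iodobutane-1,2-diol | ICC[C@@H](CO)O | intermediate
16 | (S)-1,2-bis(tert-butyldimethylsilyloxy)-4-iodobutane | ICC[C@@H](CO[Si](C)(C)C(C)(C)C)O[Si](C)(C)C(C)(C)C | intermediate
17 | (S)-3,4-bis(tert-butyldimethylsilyloxy)butyllithium | [Li]CC[C@@H](CO[Si](C)(C)C(C)(C)C)O[Si](C)(C)C(C)(C)C | intermediate
18 | 9α-hydroxy adduct, chain β on C9, (13S)-13,16-bis(silyl ether), C8 menthyloxymethyl enol acetal | CC(C)[C@@H]1CC[C@@H](C)C[C@H]1OCOC2=CC[C@@H]3C(C)(C)CCC[C@]3(C)[C@@]2(O)CC[C@@H](CO[Si](C)(C)C(C)(C)C)O[Si](C)(C)C(C)(C)C | intermediate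
19 | 9α,13(S),16-triol, C8 enol acetal | CC(C)[C@@H]1CC[C@@H](C)C[C@H]1OCOC2=CC[C@@H]3C(C)(C)CCC[C@]3(C)[C@@]2(O)CC[C@@H](CO)O | intermediate
20 | 16-tosylate of triol 19 | CC(C)[C@@H]1CC[C@@H](C)C[C@H]1OCOC2=CC[C@@H]3C(C)(C)CCC[C@]3(C)[C@@]2(O)CC[C@@H](COS(=O)(=O)c4ccc(C)cc4)O | intermediate
21 | (13S)-13,16-epoxide with free 9α-OH | CC(C)[C@@H]1CC[C@@H](C)C[C@H]1OCOC2=CC[C@@H]3C(C)(C)CCC[C@]3(C)[C@@]2(O)CC[C@H]4CO4 | intermediate
22 | (13R)-9α,13-epoxy spiro ether, C16–OH, C8 enol acetal | CC(C)[C@@H]1CC[C@@H](C)C[C@H]1OCOC2=CC[C@@H]3C(C)(C)CCC[C@]3(C)[C@@]24CC[C@H](CO)O4 | intermediate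
23 | (13R)-spiro ether keto alcohol, 8-ketone, C16–OH | O=C1CC[C@@H]2C(C)(C)CCC[C@]2(C)[C@@]13CC[C@H](CO)O3 | intermediate
24 | bromoacetyl bromide | BrCC(Br)=O | starting material
25 | C16 bromoacetate of 23 | O=C1CC[C@@H]2C(C)(C)CCC[C@]2(C)[C@@]13CC[C@H](COC(=O)CBr)O3 | intermediate
26 | spiro ether with C13–H and C16 diazoacetate, 8-ketone, 13R | O=C1CC[C@@H]2C(C)(C)CCC[C@]2(C)[C@@]13CC[C@H](COC(=O)C=[N+]=[N-])O3 | intermediate
27 | bis-spiro 15,16-lactone, 8-ketone, 13S | O=C1CC[C@@H]2C(C)(C)CCC[C@]2(C)[C@@]13CC[C@@]4(CC(=O)OC4)O3 | intermediate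
28 | 8-hydroxy 15-lactol, C8 and C15 immaterial | OC1CC[C@@H]2C(C)(C)CCC[C@]2(C)[C@@]13CC[C@@]4(CC(O)OC4)O3 | intermediate
29 | 8-hydroxy 15-methyl acetal, C8 and C15 immaterial | OC1CC[C@@H]2C(C)(C)CCC[C@]2(C)[C@@]13CC[C@@]4(CC(OC)OC4)O3 | intermediate
30 | 8-keto 15-methyl acetal | O=C1CC[C@@H]2C(C)(C)CCC[C@]2(C)[C@@]13CC[C@@]4(CC(OC)OC4)O3 | intermediate
31 | 8-trimethylsilyloxy-7-ene 15-methyl acetal | C[Si](C)(C)OC1=CC[C@@H]2C(C)(C)CCC[C@]2(C)[C@@]13CC[C@@]4(CC(OC)OC4)O3 | intermediate
32 | 6-en-8-one 15-methyl acetal | O=C1C=C[C@@H]2C(C)(C)CCC[C@]2(C)[C@@]13CC[C@@]4(CC(OC)OC4)O3 | intermediate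
33 | lithium 8α-alkoxide, 8β-methyl, 6-ene | [Li+].[O-][C@]1(C)C=C[C@@H]2C(C)(C)CCC[C@]2(C)[C@@]13CC[C@@]4(CC(OC)OC4)O3 | intermediate
34 | 8α-acetoxy-8β-methyl-6-ene 15-methyl acetal | CC(=O)O[C@]1(C)C=C[C@@H]2C(C)(C)CCC[C@]2(C)[C@@]13CC[C@@]4(CC(OC)OC4)O3 | intermediate
35 | 8α-acetoxy-7β-hydroxy-6-ketone 15-methyl acetal | CC(=O)O[C@]1(C)[C@@H](O)C(=O)[C@@H]2C(C)(C)CCC[C@]2(C)[C@@]13CC[C@@]4(CC(OC)OC4)O3 | intermediate
36 | 15-phenylseleno O,Se-acetal | CC(=O)O[C@]1(C)[C@@H](O)C(=O)[C@@H]2C(C)(C)CCC[C@]2(C)[C@@]13CC[C@@]4(CC([Se]c5ccccc5)OC4)O3 | intermediate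
37 | 15-phenylselenoxide | CC(=O)O[C@]1(C)[C@@H](O)C(=O)[C@@H]2C(C)(C)CCC[C@]2(C)[C@@]13CC[C@@]4(CC([Se](=O)c5ccccc5)OC4)O3 | intermediate
38 | CNP0275274.1, 8α-acetoxy-9α,13;15,16-diepoxy-7β-hydroxy-5β-labd-14-en-6-one, 13S | CC(=O)O[C@]1(C)[C@@H](O)C(=O)[C@@H]2C(C)(C)CCC[C@]2(C)[C@@]12CC[C@@]1(C=COC1)O2 | target

Total step count: 22. Longest linear sequence: 20 (steps 1–7 and 10–22).

The three steps most likely to fail are steps 15, 3 and 20.

In step 15 the unstabilised carbenoid may be consumed by dimerisation, by capture of adventitious water or by insertion at C12–H before it reaches C13–H. The fallback sets out from 23 and changes the carbene precursor, not only the catalyst.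
- Acylation with methyl malonyl chloride and pyridine should give the mixed methyl malonate F1.
- Diazo transfer with 4-acetamidobenzenesulfonyl azide and Et3N should give the diazomalonate F2.
- Its longer-lived and more selective acceptor–acceptor carbenoid (Rh2(OAc)4, benzene, reflux) should insert into the same C13–H to give the 14-methoxycarbonyl bis-spiro lactone F3.
- Krapcho demethoxycarbonylation (LiCl, wet DMSO, 130 °C) comes back to the route at 27.

In step 3 a long-lived C10 cation would allow bond rotation and loss of the Z-to-cis stereochemical relay, or the cascade may stall after ring A. The fallback sets out from 5 and starts the cascade with a mercuronium ion in place of a proton.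
- Hg(O2CCF3)2, a salt of divalent mercury, in MeNO2 at 0 °C and then aqueous NaCl should give the 3β-chloromercurio cis-decalin β-keto ester F4 by a more concerted, non-acidic closure.
- Radical demercuration with Bu3SnH comes back at 6.

In step 20 poor regiocontrol in the breakdown of the ruthenate ester, over-oxidation with C6–C7 cleavage, or attack on the acetal C–H may erode the ketol. The fallback sets out from 34 and separates the two oxidation events.
- OsO4 (cat.) with N-methylmorpholine N-oxide in aqueous acetone should give the 6β,7β-diol F5 from the convex face.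
- One equivalent of IBX in DMSO, which oxidises 1,2-diols without cleavage, should take the less hindered C6 carbinol, remote from the quaternary C8, to the ketone and so come back at 35.

Further compounds
F1 | step 15 | mixed methyl malonate of keto alcohol 23 | O=C1CC[C@@H]2C(C)(C)CCC[C@]2(C)[C@@]13CC[C@H](COC(=O)CC(=O)OC)O3
F2 | step 15 | C16 methyl diazomalonate | O=C1CC[C@@H]2C(C)(C)CCC[C@]2(C)[C@@]13CC[C@H](COC(=O)C(=[N+]=[N-])C(=O)OC)O3
F3 | step 15 | 14-methoxycarbonyl bis-spiro lactone, C14 immaterial | O=C1CC[C@@H]2C(C)(C)CCC[C@]2(C)[C@@]13CC[C@@]4(C(C(=O)OC)C(=O)OC4)O3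
F4 | step 3 | (±)-3β-chloromercurio cis-decalin β-keto ester | O=C1CC[C@@H]2C(C)(C)[C@@H]([Hg]Cl)CC[C@]2(C)C1C(=O)OCC=C
F5 | step 20 | 8α-acetoxy-6β,7β-diol 15-methyl acetal | CC(=O)O[C@]1(C)[C@@H](O)[C@@H](O)[C@@H]2C(C)(C)CCC[C@]2(C)[C@@]13CC[C@@]4(CC(OC)OC4)O3
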